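Ring A is cut across C1–C2 and C3–C4, so that its tetrasubstituted C2=C3 unit becomes an internal alkyne and C1, C6, C5 and C4 become a cyclobutanone. One nickel-catalysed step inserts the alkyne into the C1–C4 bond of the four-membered ketone, closing ring A and joining two enantiopure fragments. The alkyne carries C-alpha (as a silyl-protected primary alcohol) and the quaternary C1' of ring B; the cyclobutanone carries C6 with its benzyloxymethyl group. The step exploits the cyclohex-2-enone of ring A, whose C1 carbonyl and C4 methylene flank C2=C3. All three stereocentres, (R)-C-alpha, (S)-C1' and (S)-C6, are made beforehand.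

Key step: step 11

Assumption: the facial sense of the copper–carbene catalyst in step 5 cannot be predicted with certainty for this enynone, so the ligand antipode (both are accessible) is the one that a pilot run shows to deliver methyl to the Si face of C3 of 7.

Step 1
Reactants: 1 methyl (S)-3-hydroxy-2-methylpropanoate
Product: 2 methyl (S)-3-[(tert-butyldimethylsilyl)oxy]-2-methylpropanoate
Conditions: TBSCl, imidazole, DMF, 0 °C → rt
Reagents that add atoms: tert-butyldimethylsilyl chloride, CC(C)(C)[Si](C)(C)Cl
Why: standard silylation of a primary alcohol under imidazole conditions that do not enolise the ester, so the stereocentre that becomes C-alpha is untouched.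

Step 2
Reactants: 2 methyl (S)-3-[(tert-butyldimethylsilyl)oxy]-2-methylpropanoate
Product: 4 (R)-tert-butyl(dimethyl)[(2-methylbut-3-yn-1-yl)oxy]silane, via aldehyde 3 (not isolated)
Conditions: DIBAL-H, CH2Cl2, −78 °C; then MeOH, dimethyl (1-diazo-2-oxopropyl)phosphonate, K2CO3, −78 °C → rt
Reagents that add atoms: dimethyl (1-diazo-2-oxopropyl)phosphonate, CC(=O)C(=[N+]=[N-])P(=O)(OC)OC
Why: half-reduction of the ester at low temperature followed in the same flask by Ohira–Bestmann (Seyferth–Gilbert) homologation should give the terminal alkyne without isolating the epimerisable α-methyl aldehyde; the stereocentre is carried over and only its descriptor changes (S to R) through the CIP priorities.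

Step 3
Reactants: 5 dimedone (5,5-dimethylcyclohexane-1,3-dione)
Product: 6 5,5-dimethyl-3-oxocyclohex-1-en-1-yl trifluoromethanesulfonate
Conditions: Tf2O, pyridine, CH2Cl2, −78 → 0 °C
Reagents that add atoms: trifluoromethanesulfonic anhydride, O=S(=O)(OS(=O)(=O)C(F)(F)F)C(F)(F)F
Why: O-sulfonylation of the enol form of a cyclic 1,3-diketone, which reacts as a vinylogous acid.

Step 4
Reactants: 4 (R)-tert-butyl(dimethyl)[(2-methylbut-3-yn-1-yl)oxy]silane; 6 5,5-dimethyl-3-oxocyclohex-1-en-1-yl trifluoromethanesulfonate
Product: 7 3-[(R)-4-[(tert-butyldimethylsilyl)oxy]-3-methylbut-1-yn-1-yl]-5,5-dimethylcyclohex-2-en-1-one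
Conditions: Pd(PPh3)2Cl2 (3 mol%), CuI (6 mol%), Et3N, THF, rt
Reagents that add atoms: none
Why: Sonogashira coupling of an activated β-triflyloxy enone, which should proceed at room temperature; the amine base does not touch the propargylic stereocentre.

Step 5
Reactants: 7 3-[(R)-4-[(tert-butyldimethylsilyl)oxy]-3-methylbut-1-yn-1-yl]-5,5-dimethylcyclohex-2-en-1-one
Product: 8 (R)-3-[(R)-4-[(tert-butyldimethylsilyl)oxy]-3-methylbut-1-yn-1-yl]-3,5,5-trimethylcyclohexan-1-one
Conditions: MeMgBr, Cu(OTf)2 (3 mol%), chiral N-mesityl-N'-(1-hydroxyalk-2-yl)imidazolinium hexafluorophosphate (leucinol-derived carbene precursor, 4 mol%), Et2O, −30 °C; then aq. NH4Cl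
Reagents that add atoms: methylmagnesium bromide, C[Mg]Br
Why: copper-catalysed asymmetric conjugate addition of a Grignard reagent to a 3-alkynylcyclohex-2-enone, a substrate class on which carbene–copper catalysts add 1,4 and not 1,6 to give alkynyl-bearing quaternary centres; the ligand controls the face of C3 (methyl to the Si face), which sets (R) in 8 and thereby (S)-C1', and copper-mediated β-methylation of 5,5-dimethylcyclohexenones is classical despite the axial methyl group.

Step 6
Reactants: 8 (R)-3-[(R)-4-[(tert-butyldimethylsilyl)oxy]-3-methylbut-1-yn-1-yl]-3,5,5-trimethylcyclohexan-1-one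
Product: 9 p-toluenesulfonylhydrazone of 8 (C=N geometry not defined)
Conditions: TsNHNH2, EtOH, 50 °C
Reagents that add atoms: p-toluenesulfonyl hydrazide, Cc1ccc(cc1)S(=O)(=O)NN
Why: condensation of an unconjugated ketone with a sulfonyl hydrazide under near-neutral conditions that the silyl ether and the alkyne tolerate.

Step 7
Reactants: 9 p-toluenesulfonylhydrazone of 8
Product: 10 tert-butyl(dimethyl){[(R)-2-methyl-4-[(S)-1,3,3-trimethylcyclohexyl]but-3-yn-1-yl]oxy}silane
Conditions: catecholborane, CHCl3, 0 °C → rt; then NaOAc·3H2O, reflux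
Reagents that add atoms: none
Why: hydride reduction of the tosylhydrazone and acetate-induced loss of sulfinate and N2 from the diazene (a mild Wolff–Kishner-type deoxygenation) should remove the carbonyl without strong base that could isomerise the alkyne to an allene; the quaternary centre is untouched and becomes (S) only through the CIP priorities.

Step 8
Reactants: 11 cyclobutanone; 12 (S)-1-amino-2-(methoxymethyl)pyrrolidine (SAMP)
Product: 13 N-cyclobutylidene-(S)-2-(methoxymethyl)pyrrolidin-1-amine
Conditions: neat, 4 Å molecular sieves, rt → 60 °C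
Reagents that add atoms: none
Why: condensation of the ketone with the chiral hydrazine gives the SAMP hydrazone.

Step 9
Reactants: 13 N-cyclobutylidene-(S)-2-(methoxymethyl)pyrrolidin-1-amine; 14 benzyl chloromethyl ether
Product: 15 N-[(R)-2-(benzyloxymethyl)cyclobutylidene]-(S)-2-(methoxymethyl)pyrrolidin-1-amine
Conditions: LDA, THF, −78 °C; then 14, −100 → −78 °C
Reagents that add atoms: none
Why: SAMP-hydrazone alkylation, in which the methoxy-chelated lithium azaenolate is attacked by the reactive chloromethyl ether on its less hindered face; by the usual model this sets the centre that becomes (S)-C6 (formally R in the hydrazone because CH2O outranks C=N).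

Step 10
Reactants: 15 N-[(R)-2-(benzyloxymethyl)cyclobutylidene]-(S)-2-(methoxymethyl)pyrrolidin-1-amine
Product: 16 (S)-2-[(benzyloxy)methyl]cyclobutan-1-one
Conditions: sat. aq. oxalic acid, Et2O, rt
Reagents that add atoms: water, O
Why: two-phase hydrolysis of the hydrazone under mildly acidic conditions, which should neither enolise the strained ketone nor eliminate benzyl alcohol, so the new centre keeps its configuration and the auxiliary is recovered.

Step 11
Reactants: 10 tert-butyl(dimethyl){[(R)-2-methyl-4-[(S)-1,3,3-trimethylcyclohexyl]but-3-yn-1-yl]oxy}silane; 16 (S)-2-[(benzyloxy)methyl]cyclobutan-1-one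
Product: 17 (S)-6-[(benzyloxy)methyl]-2-[(R)-1-[(tert-butyldimethylsilyl)oxy]propan-2-yl]-3-[(S)-1,3,3-trimethylcyclohexyl]cyclohex-2-en-1-one
Conditions: Ni(cod)2 (15 mol%), PCy3 (30 mol%), toluene, 100 °C, slow addition of 16 (1.5 equiv)
Reagents that add atoms: none
Why: Proposed new method: zerovalent nickel should couple the C1 carbonyl of 16 and the alkyne of 10 oxidatively to an oxanickelacyclopentene in which C1 bonds to the alkyne carbon bearing the sec-alkyl group (C2) and nickel sits on the carbon bearing the 1,3,3-trimethylcyclohexyl group (C3); β-carbon elimination of the strained C1–C4 bond then gives a seven-membered alkyl(alkenyl)nickel ring and C(sp2)–C(sp3) reductive elimination forms C3–C4. The closest known reaction type is the nickel/trialkylphosphine-catalysed intermolecular insertion of internal alkynes into the carbonyl–α-carbon bond of 3-substituted cyclobutanones to give cyclohex-2-enones; a 2-substituted cyclobutanone combined with a tert-alkyl alkyne is without precedent. Ring A closes by this reductive elimination, a two-carbon ring expansion (formal [4+2]) driven by release of four-ring strain and not by a condensation at the crowded C2=C3 unit. No stereocentre is created; C-alpha, C1' and C6 are carried in unchanged because none of them is bonded to nickel and the medium is neutral, aprotic and free of base, so the enolisable C6–H and the β-benzyloxy group should survive. Two selectivities are needed: the alkyne orientation, secured by the tert-alkyl versus sec-alkyl size difference (the quaternary C1' cannot sit next to the fully substituted C1), and the site of cleavage, secured by the substituent on C6, which makes C1–C4 the less hindered bond and leads to a primary alkylnickel. The silyl ether is kept on the alkyne side by design, since it holds C-alpha at the alcohol oxidation level (no racemisation through an allene or enol) and offers no donor atom that could steer nickel to the wrong alkyne carbon.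

Step 12
Reactants: 17 (S)-6-[(benzyloxy)methyl]-2-[(R)-1-[(tert-butyldimethylsilyl)oxy]propan-2-yl]-3-[(S)-1,3,3-trimethylcyclohexyl]cyclohex-2-en-1-one
Product: 18 (S)-6-[(benzyloxy)methyl]-2-[(R)-1-hydroxypropan-2-yl]-3-[(S)-1,3,3-trimethylcyclohexyl]cyclohex-2-en-1-one
Conditions: HF·pyridine, pyridine, THF, 0 °C → rt
Reagents that add atoms: none
Why: desilylation with buffered hydrogen fluoride avoids basic fluoride sources that could epimerise C6 or eliminate benzyl alcohol from the β-alkoxy ketone.

Step 13
Reactants: 18 (S)-6-[(benzyloxy)methyl]-2-[(R)-1-hydroxypropan-2-yl]-3-[(S)-1,3,3-trimethylcyclohexyl]cyclohex-2-en-1-one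
Product: 19 (R)-2-[(S)-5-[(benzyloxy)methyl]-6-oxo-2-[(S)-1,3,3-trimethylcyclohexyl]cyclohex-1-en-1-yl]propanoic acid
Conditions: TEMPO (cat.), NaOCl (cat.), NaClO2, MeCN/phosphate buffer pH 6.7, 35 °C
Reagents that add atoms: sodium chlorite, [Na+].[O-]Cl=O
Why: TEMPO-catalysed oxidation to the aldehyde with immediate Pinnick-type chlorite oxidation near neutral pH should take the primary alcohol to the acid without letting the α-chiral aldehyde accumulate, which protects C-alpha; the benzyl ether and the hindered enone are inert.

Step 14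
Reactants: 19 (R)-2-[(S)-5-[(benzyloxy)methyl]-6-oxo-2-[(S)-1,3,3-trimethylcyclohexyl]cyclohex-1-en-1-yl]propanoic acid
Product: 20 (R)-2-[(S)-5-(hydroxymethyl)-6-oxo-2-[(S)-1,3,3-trimethylcyclohexyl]cyclohex-1-en-1-yl]propanoic acid
Conditions: H2 (1 atm), 10% Pd/C, EtOAc, rt
Reagents that add atoms: none
Why: hydrogenolysis of the benzyl ether; the tetrasubstituted C2=C3 bond, shielded by the quaternary C1', and the ketone should not be reduced at atmospheric pressure.

Step 15
Reactants: 20 (R)-2-[(S)-5-(hydroxymethyl)-6-oxo-2-[(S)-1,3,3-trimethylcyclohexyl]cyclohex-1-en-1-yl]propanoic acid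
Product: 21 (R)-2-[(S)-5-[(formyloxy)methyl]-6-oxo-2-[(S)-1,3,3-trimethylcyclohexyl]cyclohex-1-en-1-yl]propanoic acid
Conditions: AcOCHO (freshly prepared), THF, 0 °C → rt; aqueous work-up
Reagents that add atoms: acetic formic anhydride, CC(=O)OC=O
Why: O-formylation of the primary alcohol by the mixed anhydride, which transfers the formyl group selectively; no base is used, so C6 cannot epimerise and formic acid cannot be eliminated, and any mixed anhydride formed at the carboxylic acid is hydrolysed on work-up.

Compound list
1 | methyl (S)-3-hydroxy-2-methylpropanoate | C[C@@H](CO)C(=O)OC | starting material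
2 | methyl (S)-3-[(tert-butyldimethylsilyl)oxy]-2-methylpropanoate | C[C@@H](CO[Si](C)(C)C(C)(C)C)C(=O)OC | intermediate
3 | (S)-3-[(tert-butyldimethylsilyl)oxy]-2-methylpropanal (not isolated) | C[C@@H](CO[Si](C)(C)C(C)(C)C)C=O | intermediate
4 | (R)-tert-butyl(dimethyl)[(2-methylbut-3-yn-1-yl)oxy]silane | C[C@@H](CO[Si](C)(C)C(C)(C)C)C#C | intermediate
5 | dimedone (5,5-dimethylcyclohexane-1,3-dione) | CC1(C)CC(=O)CC(=O)C1 | starting material
6 | 5,5-dimethyl-3-oxocyclohex-1-en-1-yl trifluoromethanesulfonate | CC1(C)CC(=O)C=C(OS(=O)(=O)C(F)(F)F)C1 | intermediate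
7 | 3-[(R)-4-[(tert-butyldimethylsilyl)oxy]-3-methylbut-1-yn-1-yl]-5,5-dimethylcyclohex-2-en-1-one | C[C@@H](CO[Si](C)(C)C(C)(C)C)C#CC1=CC(=O)CC(C)(C)C1 | intermediate
8 | (R)-3-[(R)-4-[(tert-butyldimethylsilyl)oxy]-3-methylbut-1-yn-1-yl]-3,5,5-trimethylcyclohexan-1-one | C[C@@H](CO[Si](C)(C)C(C)(C)C)C#C[C@@]1(C)CC(=O)CC(C)(C)C1 | intermediate
9 | p-toluenesulfonylhydrazone of 8 (C=N geometry not defined) | C[C@@H](CO[Si](C)(C)C(C)(C)C)C#C[C@@]1(C)CC(=NNS(=O)(=O)c2ccc(C)cc2)CC(C)(C)C1 | intermediate
10 | tert-butyl(dimethyl){[(R)-2-methyl-4-[(S)-1,3,3-trimethylcyclohexyl]but-3-yn-1-yl]oxy}silane | C[C@@H](CO[Si](C)(C)C(C)(C)C)C#C[C@@]1(C)CCCC(C)(C)C1 | intermediate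
11 | cyclobutanone | O=C1CCC1 | starting material
12 | (S)-1-amino-2-(methoxymethyl)pyrrolidine (SAMP) | COC[C@@H]1CCCN1N | starting material
13 | N-cyclobutylidene-(S)-2-(methoxymethyl)pyrrolidin-1-amine | COC[C@@H]1CCCN1N=C1CCC1 | intermediate
14 | benzyl chloromethyl ether | ClCOCc1ccccc1 | starting material
15 | N-[(R)-2-(benzyloxymethyl)cyclobutylidene]-(S)-2-(methoxymethyl)pyrrolidin-1-amine (C=N geometry not defined) | COC[C@@H]1CCCN1N=C1CC[C@H]1COCc1ccccc1 | intermediate
16 | (S)-2-[(benzyloxy)methyl]cyclobutan-1-one | O=C1CC[C@H]1COCc1ccccc1 | intermediate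
17 | (S)-6-[(benzyloxy)methyl]-2-[(R)-1-[(tert-butyldimethylsilyl)oxy]propan-2-yl]-3-[(S)-1,3,3-trimethylcyclohexyl]cyclohex-2-en-1-one | C[C@@H](CO[Si](C)(C)C(C)(C)C)C1=C([C@@]2(C)CCCC(C)(C)C2)CC[C@@H](COCc3ccccc3)C1=O | intermediate
18 | (S)-6-[(benzyloxy)methyl]-2-[(R)-1-hydroxypropan-2-yl]-3-[(S)-1,3,3-trimethylcyclohexyl]cyclohex-2-en-1-one | C[C@@H](CO)C1=C([C@@]2(C)CCCC(C)(C)C2)CC[C@@H](COCc3ccccc3)C1=O | intermediate
19 | (R)-2-[(S)-5-[(benzyloxy)methyl]-6-oxo-2-[(S)-1,3,3-trimethylcyclohexyl]cyclohex-1-en-1-yl]propanoic acid | C[C@@H](C(=O)O)C1=C([C@@]2(C)CCCC(C)(C)C2)CC[C@@H](COCc3ccccc3)C1=O | intermediate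
20 | (R)-2-[(S)-5-(hydroxymethyl)-6-oxo-2-[(S)-1,3,3-trimethylcyclohexyl]cyclohex-1-en-1-yl]propanoic acid | C[C@@H](C(=O)O)C1=C([C@@]2(C)CCCC(C)(C)C2)CC[C@@H](CO)C1=O | intermediate
21 | (R)-2-[(S)-5-[(formyloxy)methyl]-6-oxo-2-[(S)-1,3,3-trimethylcyclohexyl]cyclohex-1-en-1-yl]propanoic acid | C[C@@H](C(=O)O)C1=C([C@@]2(C)CCCC(C)(C)C2)CC[C@@H](COC=O)C1=O | target

Total step count: 15. Longest linear sequence: 11 steps (1 → 21 through steps 1, 2, 4, 5, 6, 7, 11, 12, 13, 14 and 15).

Steps most likely to fail

Step 11. The hindered alkyne may not enter the oxidative cyclisation, so that the cyclobutanone is consumed by decarbonylation or oligomerisation. Alternatively, nickel may cleave the substituted C1–C6 bond and then lose benzyloxide, or C6 may epimerise at 100 °C. The fallback sets out from alkyne 10 and cyclobutanone 16 and makes the same two bonds one at a time. Alkyne 10 is converted with Ti(OiPr)4 and i-PrMgCl (Et2O, −78 → −40 °C) into its titanium–alkyne complex, which adds to the carbonyl of 16 through the less hindered alkyne carbon and so forms C1–C2. Iodine then cleaves the remaining C3–titanium bond with retention and should give (2S)-2-[(benzyloxy)methyl]-1-{(1Z,3R)-4-[(tert-butyldimethylsilyl)oxy]-1-iodo-3-methyl-1-[(S)-1,3,3-trimethylcyclohexyl]but-1-en-2-yl}cyclobutan-1-ol F1 (carbinol configuration of no consequence). Heating F1 with Pd(OAc)2, a bulky phosphine and Cs2CO3 in toluene at 80 °C should close ring A and return to enone 17. The sequence is oxidative addition of zerovalent palladium into the C3–I bond, formation of the palladium alkoxide, β-carbon elimination of the C1–C4 bond and C–C reductive elimination. This is the ring-opening coupling of tert-cyclobutanols with organic halides, used here in its intramolecular form.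

Step 5. The gem-dimethyl group next to the β-carbon may slow the conjugate addition enough for 1,2- or 1,6-addition to compete, and the catalyst may discriminate the faces of C3 poorly; the resulting C1' epimers would be hard to separate later. The fallback sets out from alkyne 4 and moves the stereo-defining step to a substrate inside the established scope. Cyclohexane-1,3-dione (commercial) is converted with Tf2O and pyridine into 3-oxocyclohex-1-en-1-yl trifluoromethanesulfonate F2. Sonogashira coupling with 4 gives 3-[(R)-4-[(tert-butyldimethylsilyl)oxy]-3-methylbut-1-yn-1-yl]cyclohex-2-en-1-one F3. The same copper–carbene-catalysed methyl Grignard addition then gives (S)-3-[(R)-4-[(tert-butyldimethylsilyl)oxy]-3-methylbut-1-yn-1-yl]-3-methylcyclohexan-1-one F4. Geminal dimethylation of its carbonyl carbon with Me2TiCl2 (from Me2Zn and TiCl4, CH2Cl2, −30 → 0 °C) turns that carbon directly into C3' and rejoins the route at alkyne 10, so steps 6 and 7 are no longer needed.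

Step 9. Facial control in the strained four-ring azaenolate may be incomplete, a second alkylation may occur, and the α-centre may erode during hydrazone cleavage in step 10. The fallback sets out from cyclobutanone 11 and replaces the auxiliary by enamine catalysis. An (S)-proline-catalysed aldol reaction with aqueous formaldehyde (DMSO, rt) should give (S)-2-(hydroxymethyl)cyclobutan-1-one F5, the same sense as for other cyclic ketones. F5 is benzylated under acid catalysis with benzyl 2,2,2-trichloroacetimidate and TfOH (cat.) in CH2Cl2 at 0 °C, which returns to ketone 16 without any basic step.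

Further compounds
F1 | step 11 | (2S)-2-[(benzyloxy)methyl]-1-{(1Z,3R)-4-[(tert-butyldimethylsilyl)oxy]-1-iodo-3-methyl-1-[(S)-1,3,3-trimethylcyclohexyl]but-1-en-2-yl}cyclobutan-1-ol | C[C@@H](CO[Si](C)(C)C(C)(C)C)/C(=C(/I)[C@@]1(C)CCCC(C)(C)C1)C1(O)CC[C@H]1COCc1ccccc1
F2 | step 5 | 3-oxocyclohex-1-en-1-yl trifluoromethanesulfonate | O=C1C=C(OS(=O)(=O)C(F)(F)F)CCC1
F3 | step 5 | 3-[(R)-4-[(tert-butyldimethylsilyl)oxy]-3-methylbut-1-yn-1-yl]cyclohex-2-en-1-one | C[C@@H](CO[Si](C)(C)C(C)(C)C)C#CC1=CC(=O)CCC1
F4 | step 5 | (S)-3-[(R)-4-[(tert-butyldimethylsilyl)oxy]-3-methylbut-1-yn-1-yl]-3-methylcyclohexan-1-one | C[C@@H](CO[Si](C)(C)C(C)(C)C)C#C[C@@]1(C)CCCC(=O)C1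
F5 | step 9 | (S)-2-(hydroxymethyl)cyclobutan-1-one | O=C1CC[C@H]1CO
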